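The side chain is attached at its benzylic/vinylic junction, C1′–C2′, instead of the usual aryl–C1′ bond. The plan exploits the C2 and C4 hydroxyls that flank ring carbon C3. A C3–CH2NMe2 Mannich base of 2,4,6-trihydroxybenzophenone is a latent ortho-quinone methide, and its exocyclic methylene is alkenylated by an (E)-alkenylboronic acid delivered from a phenol-bound boron. In one protecting-group-free operation the key step forms C1′–C2′, keeps the E-trisubstituted alkene and gives the target directly. The boronic acid already carries the (R)-carbinol (CBS reduction) and comes from one-pot methylalumination/borylation of a terminal alkyne.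

Key step: step 6

Remark: the ring is numbered C1 (benzoyl), C2/C4/C6 (OH), C3 (side chain), C5 (H), and the side chain C1′ (benzylic CH2) to C8′ (=CH2). The carbinol centre C6′ of the target SMILES is R. 2,4,6-Trihydroxybenzophenone and pent-4-ynoic acid are taken as catalogue compounds.

Step 1
Reactants: 1 pent-4-ynoic acid
Product: 2 N-methoxy-N-methylpent-4-ynamide
Conditions: CDI, CH2Cl2, 0 °C → rt; then MeNHOMe·HCl, rt
Reagents that add atoms: N,O-dimethylhydroxylamine hydrochloride (CNOC.Cl)
Why: Amide coupling through the acyl imidazolide gives the N-methoxy-N-methylamide, so that the next step stops at the ketone.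

Step 2
Reactants: 2 N-methoxy-N-methylpent-4-ynamide
Product: 3 2-methylhept-1-en-6-yn-3-one
Conditions: CH2=C(CH3)MgBr (2.2 equiv), THF, −20 → 0 °C; inverse quench into cold 1 M HCl
Reagents that add atoms: isopropenylmagnesium bromide (C=C(C)[Mg]Br)
Why: Weinreb ketone synthesis, in which the chelated tetrahedral adduct prevents over-addition, the extra Grignard reagent covers deprotonation of the terminal alkyne, and the inverse acidic quench keeps the liberated amine from adding to the enone.

Step 3
Reactants: 3 2-methylhept-1-en-6-yn-3-one
Product: 4 (3R)-2-methylhept-1-en-6-yn-3-ol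
Conditions: (S)-Me-CBS (20 mol %), catecholborane, toluene, −78 °C; MeOH, then aq. NaOH wash
Reagents that add atoms: none
Why: Corey–Bakshi–Shibata reduction, in which the ketone binds the oxazaborolidine anti to the larger α-branched isopropenyl group and hydride is delivered to the face that gives the (R)-carbinol (the same sense as acetophenone to (R)-1-phenylethanol with the (S)-catalyst); this sets C6′, and catecholborane at −78 °C should leave the alkyne and alkene untouched.

Step 4
Reactants: 4 (3R)-2-methylhept-1-en-6-yn-3-ol
Product: 7 [(1E,5R)-5-hydroxy-2,6-dimethylhepta-1,6-dien-1-yl]boronic acid, via alkenylalane 5 (not isolated), via dimethyl boronate 6 (not isolated)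
Conditions: Me3Al (3 equiv), Cp2ZrCl2 (25 mol %), CH2Cl2, 0 °C → rt; then B(OMe)3, 0 °C → rt; aq. NH4Cl
Reagents that add atoms: trimethylaluminium (C[Al](C)C), trimethyl borate (COB(OC)OC), water (O)
Why: Negishi carboalumination (zirconium-catalysed syn-methylalumination of the terminal alkyne) puts aluminium on the terminal carbon cis to the new methyl, which fixes the E-trisubstituted geometry, and aluminium-to-boron transmetalation with a borate ester proceeds with retention; the hydroxyl is carried as its aluminium alkoxide and the carbinol centre is not touched.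

Step 5
Reactants: 8 2,4,6-trihydroxybenzophenone
Product: 9 {3-[(dimethylamino)methyl]-2,4,6-trihydroxyphenyl}(phenyl)methanone
Conditions: CH2=NMe2+ I− (1.0 equiv), MeCN, 0 °C → rt; then aq. NaHCO3
Reagents that add atoms: dimethyl(methylidene)ammonium iodide (C=[N+](C)C.[I-])
Why: Mannich aminomethylation of the electron-rich phloroglucinol ring at C3 (equivalent to C5); one equivalent of preformed iminium salt and precipitation of the deactivated ammonium salt should hold the reaction at mono-substitution.

Step 6
Reactants: 9 {3-[(dimethylamino)methyl]-2,4,6-trihydroxyphenyl}(phenyl)methanone, 7 [(1E,5R)-5-hydroxy-2,6-dimethylhepta-1,6-dien-1-yl]boronic acid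
Product: 11 phenyl{2,4,6-trihydroxy-3-[(2E,6R)-6-hydroxy-3,7-dimethylocta-2,7-dien-1-yl]phenyl}methanone, via ortho-quinone methide 10 (not isolated)
Conditions: 7 (1.5 equiv), 9 added slowly, 4 Å MS, 1,4-dioxane (0.05 M), 50–70 °C; pH 5 aqueous work-up
Reagents that add atoms: none
Why: This is a conjugate alkenylation of an in situ ortho-quinone methide by a phenol-bound alkenylboron (Petasis-type boron-to-carbon transfer; the closest known type is the addition of alkenylboronates to ortho-quinone methides generated from ortho-hydroxybenzyl precursors): boronic acid 7 condenses with the C2/C4 hydroxyl of 9 and is chelated by the benzylic amine, C–N heterolysis expels Me2NH and unmasks quinone methide 10 with its carbonyl oxygen still coordinated to tetracoordinate boron, and the alkenyl group migrates from boron to the exocyclic CH2 through a six-membered cyclic transition state, which rearomatises the ring. No ring is closed in the product (only a transient O–B chelate, hydrolysed on work-up) and no stereocentre is formed; the C6′ carbinol centre of 7 is remote from the reacting atoms and is carried through unchanged. The step needs retention of the E geometry, which the concerted intramolecular transfer secures because the migrating sp2 carbon keeps its configuration, and ipso selectivity, which is secured because only the boron-bearing carbon can reach the methylene terminus. It also needs chemoselectivity over C5-arylation (methylene-bridged dimers) and over hetero-Diels–Alder capture by the isopropenyl group, which is favoured by intramolecular delivery, the absence of added base, dilution and the excess of 7. Double alkylation cannot occur because 9 carries a single aminomethyl group.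

Compound list
1 | pent-4-ynoic acid | C#CCCC(=O)O | starting material
2 | N-methoxy-N-methylpent-4-ynamide | C#CCCC(=O)N(C)OC | intermediate
3 | 2-methylhept-1-en-6-yn-3-one | C=C(C)C(=O)CCC#C | intermediate
4 | (3R)-2-methylhept-1-en-6-yn-3-ol | C=C(C)[C@H](O)CCC#C | intermediate
5 | dimethyl[(1E,5R)-5-(dimethylalumanyloxy)-2,6-dimethylhepta-1,6-dien-1-yl]alane (alkenylalane, not isolated) | C=C(C)[C@H](O[Al](C)C)CC/C(C)=C/[Al](C)C | intermediate
6 | dimethyl [(1E,5R)-5-(dimethylalumanyloxy)-2,6-dimethylhepta-1,6-dien-1-yl]boronate (dimethyl boronate, not isolated) | C=C(C)[C@H](O[Al](C)C)CC/C(C)=C/B(OC)OC | intermediate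
7 | [(1E,5R)-5-hydroxy-2,6-dimethylhepta-1,6-dien-1-yl]boronic acid | C=C(C)[C@H](O)CC/C(C)=C/B(O)O | intermediate
8 | 2,4,6-trihydroxybenzophenone | O=C(c1ccccc1)c1c(O)cc(O)cc1O | starting material
9 | {3-[(dimethylamino)methyl]-2,4,6-trihydroxyphenyl}(phenyl)methanone | CN(C)Cc1c(O)cc(O)c(C(=O)c2ccccc2)c1O | intermediate
10 | 4-benzoyl-3,5-dihydroxy-6-methylidenecyclohexa-2,4-dien-1-one (ortho-quinone methide, boron-bound, not isolated) | C=C1C(=O)C=C(O)C(C(=O)c2ccccc2)=C1O | intermediate
11 | phenyl{2,4,6-trihydroxy-3-[(2E,6R)-6-hydroxy-3,7-dimethylocta-2,7-dien-1-yl]phenyl}methanone | C=C(C)[C@H](O)CC/C(C)=C/Cc1c(O)cc(O)c(C(=O)c2ccccc2)c1O | target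

Total steps: 6. Longest linear sequence: 5 steps (steps 1, 2, 3, 4 and 6).

Steps most likely to fail

Step 6. Self-condensation of the quinone methide through C5 of a second arene, or hetero-Diels–Alder capture by the isopropenyl group, may outrun the boron-to-carbon transfer. The fallback is a protected sp3–sp2 cross-coupling that forms the same bond. It sets out from 8. Vilsmeier–Haack formylation (POCl3, DMF, EtOAc, then aqueous hydrolysis) should give 3-benzoyl-2,4,6-trihydroxybenzaldehyde F1. MOMCl/NaH in DMF should give 3-benzoyl-2,4,6-tris(methoxymethoxy)benzaldehyde F2. NaBH4 (MeOH, 0 °C) should reduce only the aldehyde, leaving the hindered diaryl ketone, to give [3-(hydroxymethyl)-2,4,6-tris(methoxymethoxy)phenyl](phenyl)methanone F3. MsCl, Et3N and LiCl (THF, 0 °C) should give [3-(chloromethyl)-2,4,6-tris(methoxymethoxy)phenyl](phenyl)methanone F4, which is used crude. Alkyne 4 is carboaluminated as in step 4 to alane 5, and excess Me3Al is removed in vacuo. Alane 5 is then coupled with F4 under Ni(0) catalysis (NiCl2(PPh3)2/n-BuLi, THF, rt; Negishi-type alkenylalane–benzyl chloride coupling) to give the tris(methoxymethyl) ether of the target F5. Brief HCl in MeOH at rt removes the MOM groups, and the route is rejoined at 11.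

Step 4. Aluminium-to-boron exchange may be incomplete, methyl may transfer in competition, or the alkenyl–metal bond may be protonated on work-up. The fallback sets out from 4. Alane 5 is generated as before and quenched with I2 (THF, −30 °C), the classical carboalumination–iodination, to give (3R,6E)-7-iodo-2,6-dimethylhepta-1,6-dien-3-ol F6. Miyaura borylation (B2pin2, PdCl2(PPh3)2, PPh3, KOPh, toluene, 50 °C) should give (3R,6E)-2,6-dimethyl-7-(4,4,5,5-tetramethyl-1,3,2-dioxaborolan-2-yl)hepta-1,6-dien-3-ol F7. NaIO4/NH4OAc in acetone–water cleaves the pinacol ester, and the route is rejoined at 7.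

Step 3. Enantioface discrimination between the isopropenyl group and the CH2CH2 chain may be insufficient, or the alkyne may be hydroborated. The fallback replaces asymmetric reduction by resolution and sets out from 3. Luche reduction (NaBH4, CeCl3·7H2O, MeOH, −40 °C) should give racemic 2-methylhept-1-en-6-yn-3-ol F8. Sharpless kinetic resolution (Ti(OiPr)4, L-(+)-DIPT, TBHP 0.6 equiv, 4 Å MS, CH2Cl2, −20 °C) should epoxidise the (S)-enantiomer faster, to (1S)-1-[(2R)-2-methyloxiran-2-yl]pent-4-yn-1-ol F9. The unreacted (R)-alcohol is separated by chromatography, and the route is rejoined at 4.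

Further compounds
F1 | step 6 | 3-benzoyl-2,4,6-trihydroxybenzaldehyde | O=Cc1c(O)cc(O)c(C(=O)c2ccccc2)c1O
F2 | step 6 | 3-benzoyl-2,4,6-tris(methoxymethoxy)benzaldehyde | O=Cc1c(OCOC)cc(OCOC)c(C(=O)c2ccccc2)c1OCOC
F3 | step 6 | [3-(hydroxymethyl)-2,4,6-tris(methoxymethoxy)phenyl](phenyl)methanone | OCc1c(OCOC)cc(OCOC)c(C(=O)c2ccccc2)c1OCOC
F4 | step 6 | [3-(chloromethyl)-2,4,6-tris(methoxymethoxy)phenyl](phenyl)methanone | ClCc1c(OCOC)cc(OCOC)c(C(=O)c2ccccc2)c1OCOC
F5 | step 6 | {3-[(2E,6R)-6-hydroxy-3,7-dimethylocta-2,7-dien-1-yl]-2,4,6-tris(methoxymethoxy)phenyl}(phenyl)methanone | C=C(C)[C@H](O)CC/C(C)=C/Cc1c(OCOC)cc(OCOC)c(C(=O)c2ccccc2)c1OCOC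
F6 | step 4 | (3R,6E)-7-iodo-2,6-dimethylhepta-1,6-dien-3-ol | C=C(C)[C@H](O)CC/C(C)=C/I
F7 | step 4 | (3R,6E)-2,6-dimethyl-7-(4,4,5,5-tetramethyl-1,3,2-dioxaborolan-2-yl)hepta-1,6-dien-3-ol | C=C(C)[C@H](O)CC/C(C)=C/B1OC(C)(C)C(C)(C)O1
F8 | step 3 | rac-2-methylhept-1-en-6-yn-3-ol | C=C(C)C(O)CCC#C
F9 | step 3 | (1S)-1-[(2R)-2-methyloxiran-2-yl]pent-4-yn-1-ol | C#CCC[C@H](O)[C@@]1(C)CO1
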